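**Plan**

- Retrosynthetic cuts: the C2–O ester; the C13 vinyl carbinol (back through a 13,14-epoxy-15-iodide and an E-allylic alcohol to a C13 methyl ketone and a terminal alkene); C8–C17 (methyl onto a C7=C8 enol triflate); C9–C20 (reductive opening of a 9,10-methano C8 ketone); C9–C20 plus C10–C20 (CH2 onto C9=C10); C9=C10 and C5–C6 (annulation of ring B onto a dimedone enol ether with an α-silyl vinyl ketone).
- Forward order: ring A is dimedone; ring B is annulated onto it (Michael addition at C5, aldol condensation of C9 onto C10); the cyclopropane is fused across C9–C10 and opened to the trans-decalin; C17, the C13 carbinol and the senecioate follow. The side chain is carried from the start as a but-3-enyl group.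
- Enabling feature: the quaternary ring-fusion carbon C10 (C20 trans to H5, cis to the C9 chain) is β to C8, the ring-B carbon that ends as the methyl-bearing sp2 carbon. An oxygen on C8 can therefore first, as a hydroxyl, steer CH2 onto C9=C10 and then, as a ketone, trigger cleavage of C9–C20 so that C20 stays on C10.
- Stereochemistry: C8 carbinol by oxazaborolidine-controlled reduction of the racemic enone, which resolves C5 through separation of diastereomers; C10 by hydroxyl-directed CH2 delivery; C9 by axial protonation and equilibration next to the C8 ketone; C2 by dissolving-metal (thermodynamic) reduction; C13 by Sharpless epoxidation.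

Key step: step 8

Remark: locants follow labdane numbering (ring A C1–C5 and C10, ring B C5–C10, C17 on C8, C20 on C10, side chain C11–C16), and "ent-labdane" names denote the ring-fusion configuration of the target (H5 and H9 on one face, C20 and the C9 chain on the other). It is assumed that the usual models hold for the oxazaborolidine reduction (C9=C10 arm as the large group) and for the titanium tartrate epoxidation; amide bases are commercial solutions.

**Route**

Step 1
Reactants: 1 hex-5-enoic acid
Product: 3 N-methoxy-N-methylhex-5-enamide, via 1-(hex-5-enoyl)imidazole 2 (not isolated)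
Conditions: 1,1'-carbonyldiimidazole, CH2Cl2, rt; then MeNH(OMe)·HCl, rt
Reagents that add atoms: N,O-dimethylhydroxylamine hydrochloride, CNOC.Cl
Why: Activation of the acid as its acyl imidazole and aminolysis (Weinreb amide synthesis) should be clean because the acid has no other electrophilic site.

Step 2
Reactants: 4 (1-bromovinyl)trimethylsilane; 3 N-methoxy-N-methylhex-5-enamide
Product: 6 2-(trimethylsilyl)octa-1,7-dien-3-one, via [1-(trimethylsilyl)vinyl]magnesium bromide 5 (not isolated)
Conditions: Mg turnings, THF, reflux; then 3, THF, 0 °C; reaction mixture poured into cold 1 M HCl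
Reagents that add atoms: none
Why: Weinreb ketone synthesis: the chelated magnesium adduct should persist until the acidic quench, which also protonates the released methoxy(methyl)amine so that it cannot add to the new α-silyl enone.

Step 3
Reactants: 7 dimedone (5,5-dimethylcyclohexane-1,3-dione)
Product: 8 3-methoxy-5,5-dimethylcyclohex-2-en-1-one
Conditions: MeOH, HC(OMe)3, p-toluenesulfonic acid monohydrate (cat.), rt to 40 °C
Reagents that add atoms: methanol, CO
Why: Acid-catalysed enol etherification of a cyclic 1,3-dione, with the orthoformate removing water; the two carbonyls are equivalent, so only one vinylogous ester can form.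

Step 4
Reactants: 8 3-methoxy-5,5-dimethylcyclohex-2-en-1-one; 6 2-(trimethylsilyl)octa-1,7-dien-3-one
Product: 10 3-methoxy-5,5-dimethyl-6-[3-oxo-2-(trimethylsilyl)oct-7-en-1-yl]cyclohex-2-en-1-one (racemic), via lithium 5-methoxy-3,3-dimethylcyclohexa-1,5-dien-1-olate 9 (not isolated)
Conditions: LiN(iPr)2, THF, −78 °C; then 6, −78 to −40 °C; aq NH4Cl
Reagents that add atoms: none
Why: Kinetic deprotonation of the vinylogous ester can only take place at the α′ carbon (the future C5), and the cross-conjugated enolate should undergo Michael addition to the α-silyl vinyl ketone, whose silyl group stabilises the adduct enolate and suppresses polymerisation; C5 is formed racemic.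

Step 5
Reactants: 10 silylated Michael adduct
Product: 12 1-(but-3-en-1-yl)-7-methoxy-5,5-dimethyl-4,4a,5,6-tetrahydronaphthalen-2(3H)-one (racemic), via 3-methoxy-5,5-dimethyl-6-(3-oxooct-7-en-1-yl)cyclohex-2-en-1-one 11 (not isolated)
Conditions: NaOMe (0.3 equiv), MeOH, reflux
Reagents that add atoms: none
Why: Methoxide should cleave the C–Si bond of the α-silyl ketone and then effect intramolecular aldol condensation of C9 onto the C10 carbonyl (Robinson annulation), dehydration being driven by the extended conjugation of the alkoxy dienone; methoxide matches the enol ether, so the alkoxy group cannot be scrambled.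

Step 6
Reactants: 12 methoxy dienone
Product: 14 1-(but-3-en-1-yl)-7,7-(ethylenedioxy)-5,5-dimethyl-4,4a,5,6,7,8-hexahydronaphthalen-2(3H)-one (racemic), via 2-hydroxyethyl dienol ether 13 (not isolated)
Conditions: HOCH2CH2OH (excess), pyridinium p-toluenesulfonate (cat.), benzene, reflux, condensate returned through 4 Å sieves to remove MeOH
Reagents that add atoms: ethylene glycol, OCCO
Why: Acid-catalysed acetal exchange at C2 (alkoxy interchange at the enol ether carbon, then addition of the pendant hydroxyl across C1=C2) should be downhill because a conjugated C9=C10–C8 enone remains and methanol is removed, while C8, the hindered α-branched carbonyl, never gives up its oxygen under anhydrous conditions; the same reaction type gives mono-ketals from enol ethers of cyclohexane-1,3-diones.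

Step 7
Reactants: 14 racemic ketal enone
Product: 15 (2R,4aR)-1-(but-3-en-1-yl)-7,7-(ethylenedioxy)-5,5-dimethyl-2,3,4,4a,5,6,7,8-octahydronaphthalen-2-ol (labdane 5R,8R)
Conditions: (S)-1-methyl-3,3-diphenyltetrahydro-1H,3H-pyrrolo[1,2-c][1,3,2]oxazaborole (0.2 equiv), catecholborane, toluene, −78 °C; aq NaOH work-up; chromatographic separation of the two diastereomeric carbinols
Reagents that add atoms: none
Why: Corey–Bakshi–Shibata reduction: with the tetrasubstituted C9=C10 arm as the large group the (S)-catalyst should give the (8R)-carbinol from both enantiomers of 14, so the racemate becomes two separable diastereomers, of which the one with C8–OH anti to H5 is kept; catecholborane at −78 °C does not hydroborate the terminal alkene.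

Step 8
Reactants: 15 anti allylic alcohol
Product: 18 (8R)-2,2-(ethylenedioxy)-9,20-cyclo-15,16,17-trinor-ent-labd-13-en-8-ol (OH syn to the C20 bridge), via ethylzinc alkoxide 16 (not isolated), via iodomethylzinc alkoxide 17 (not isolated)
Conditions: Et2Zn (2.2 equiv), CH2Cl2, 0 °C; then CH2I2 (2.5 equiv), 0 °C to rt; aq NH4Cl
Reagents that add atoms: diiodomethane, ICI
Why: Et2Zn deprotonates the C8 hydroxyl, exchange with CH2I2 places a Zn–CH2I carbenoid on the alkoxide oxygen, and CH2 is transferred to C9=C10 in one concerted butterfly-type step that forms C9–C20 and C10–C20 together. The closest known reaction type is the hydroxyl-directed Simmons–Smith cyclopropanation (Furukawa variant) of cyclohex-2-en-1-ols. The three-membered ring closes by a single concerted [2+1] addition across the alkene, without an open-chain intermediate. Both new stereocentres, C9 and C10, are controlled by the C8 carbinol centre: delivery occurs on the hydroxyl face, which is anti to H5, so C20 ends trans to H5. The step needs face selectivity and selectivity over the terminal alkene; the first is secured by the allylic alkoxide, the second by the rate gain of the oxygen-bound carbenoid, by the electron-rich tetrasubstituted alkene and by keeping the carbenoid to a small excess at 0 °C.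

Step 9
Reactants: 18 cyclopropyl carbinol
Product: 19 2,2-(ethylenedioxy)-9,20-cyclo-15,16,17-trinor-ent-labd-13-en-8-one
Conditions: nPr4NRuO4 (5 mol %), N-methylmorpholine N-oxide, 4 Å sieves, CH2Cl2, rt
Reagents that add atoms: none
Why: Ley–Griffith oxidation under neutral conditions should give the ketone without acid-induced cyclopropylcarbinyl rearrangement or loss of the ketal.

Step 10
Reactants: 19 cyclopropyl ketone
Product: 21 2,2-(ethylenedioxy)-15,16,17-trinor-ent-labd-13-en-8-one, via lithium enolate 20 (not isolated)
Conditions: Li (2.5 equiv), NH3(l)/THF, −78 °C; solid NH4Cl; then NaOMe (cat.), MeOH, rt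
Reagents that add atoms: none
Why: Dissolving-metal reduction of a conjugated cyclopropyl ketone: electron transfer to the C8 carbonyl should cleave the exocyclic C9–C20 bond, the one aligned with the carbonyl π system, leaving C20 as the methyl on C10 and a C8(9) enolate; protonation opposite the axial C20 methyl and the base equilibration place the C9 chain equatorial, cis to C20.

Step 11
Reactants: 21 C8 ketone
Product: 23 2,2-(ethylenedioxy)-15,16,17-trinor-ent-labda-7,13-dien-8-yl trifluoromethanesulfonate, via potassium enolate 22 (not isolated)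
Conditions: KN(SiMe3)2, THF, −78 °C; then PhNTf2, −78 to 0 °C; aq NH4Cl
Reagents that add atoms: N-phenylbis(trifluoromethanesulfonimide), O=S(=O)(N(c1ccccc1)S(=O)(=O)C(F)(F)F)C(F)(F)F
Why: Kinetic deprotonation by the bulky amide should occur at the C7 methylene and not at the hindered C9 methine, and O-sulfonylation (enol triflate formation) fixes the C7=C8 position of the ring-B alkene.

Step 12
Reactants: 23 enol triflate
Product: 24 2,2-(ethylenedioxy)-15,16-dinor-ent-labda-7,13-diene
Conditions: MeMgBr, Fe(acac)3 (5 mol %), THF/N-methylpyrrolidone, −30 to 0 °C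
Reagents that add atoms: methylmagnesium bromide, C[Mg]Br
Why: Iron-catalysed Kumada-type coupling of an alkenyl triflate with a methyl Grignard reagent should install C17 without moving the alkene; ketal and terminal alkene are inert.

Step 13
Reactants: 24 diene
Product: 25 2,2-(ethylenedioxy)-14,15-dinor-ent-labd-7-en-13-one
Conditions: PdCl2 (10 mol %), Cu(OAc)2 (20 mol %), O2 (1 atm), N,N-dimethylacetamide/H2O 7:1, rt
Reagents that add atoms: water, O
Why: Tsuji–Wacker oxidation is selective for the monosubstituted alkene and gives the methyl ketone by Markovnikov hydroxypalladation; the trisubstituted C7=C8 alkene does not compete, and the acetate co-oxidant keeps the medium mild for the ketal.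

Step 14
Reactants: 25 methyl ketone
Product: 26 ethyl (13E)-2,2-(ethylenedioxy)-ent-labda-7,13-dien-15-oate
Conditions: (EtO)2P(O)CH2CO2Et, NaH, THF, 0 °C to reflux; E isomer separated from Z by chromatography
Reagents that add atoms: triethyl phosphonoacetate, CCOC(=O)CP(=O)(OCC)OCC
Why: Horner–Wadsworth–Emmons olefination of the methyl ketone should favour the E enoate (ester trans to the C12 chain); the minor Z isomer must be removed because it would lead to the opposite C13 configuration.

Step 15
Reactants: 26 E enoate
Product: 27 (13E)-2,2-(ethylenedioxy)-ent-labda-7,13-dien-15-ol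
Conditions: iBu2AlH (2.3 equiv), CH2Cl2, −78 °C; aq potassium sodium tartrate
Reagents that add atoms: none
Why: 1,2-Reduction of the unsaturated ester by the aluminium hydride gives the allylic alcohol and leaves ketal and alkenes untouched.

Step 16
Reactants: 27 E allylic alcohol
Product: 28 (13S,14S)-13,14-epoxy-2,2-(ethylenedioxy)-ent-labd-7-en-15-ol
Conditions: Ti(OiPr)4 (10 mol %), diethyl L-(+)-tartrate (12 mol %), tBuOOH, 4 Å sieves, CH2Cl2, −20 °C
Reagents that add atoms: tert-butyl hydroperoxide, CC(C)(C)OO
Why: Sharpless asymmetric epoxidation: the L-(+)-tartrate catalyst should give the (2S,3S)-type epoxy alcohol from an E-3-methyl allylic alcohol, which sets C13 as S under reagent control independent of the remote ring stereocentres; the isolated C7=C8 alkene is not epoxidised.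

Step 17
Reactants: 28 epoxy alcohol
Product: 29 13,14-epoxy-2,2-(ethylenedioxy)-15-iodo-ent-labd-7-ene (epoxide as in 28)
Conditions: I2, PPh3, imidazole, CH2Cl2, 0 °C
Reagents that add atoms: iodine, II
Why: Appel-type iodination of the primary alcohol is an SN2 displacement at C15 that leaves the epoxide intact.

Step 18
Reactants: 29 epoxy iodide
Product: 30 (13S)-2,2-(ethylenedioxy)-ent-labda-7,14-dien-13-ol
Conditions: Zn dust, EtOH, reflux; aq NH4Cl
Reagents that add atoms: none
Why: Zinc insertion into the C–I bond followed by β-elimination with epoxide opening (reductive elimination of a 2,3-epoxy iodide) forms C14=C15 while the C13–O bond is untouched, so C13 keeps its S configuration.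

Step 19
Reactants: 30 ketal carbinol
Product: 31 (13S)-13-hydroxy-ent-labda-7,14-dien-2-one
Conditions: pyridinium p-toluenesulfonate (cat.), acetone/H2O, 45 °C
Reagents that add atoms: water, O
Why: Mild acid hydrolysis of the dioxolane, helped by relief of the 1,3-diaxial strain between a ketal oxygen and the C20 and axial C4 methyl groups, should free the C2 ketone under conditions too weak to ionise the tertiary allylic alcohol or move the C7=C8 alkene.

Step 20
Reactants: 31 hydroxy ketone
Product: 32 (2R,13S)-ent-labda-7,14-diene-2,13-diol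
Conditions: Li, NH3(l)/THF, tBuOH, −78 °C; solid NH4Cl
Reagents that add atoms: none
Why: Dissolving-metal reduction of the hindered ketone should give the thermodynamically preferred equatorial alcohol (2R), with hydrogen placed axially between the C20 and axial C4 methyl groups, whereas hydride reagents would attack from the open equatorial side and give the axial alcohol; isolated alkenes and the tertiary alkoxide are not reduced at −78 °C.

Step 21
Reactants: 32 diol
Product: 33 (2R,5R,9R,10R,13S)-13-hydroxylabda-7,14-dien-2-yl 3-methylbut-2-enoate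
Conditions: 3-methylbut-2-enoic acid, N,N'-dicyclohexylcarbodiimide, 4-(dimethylamino)pyridine (cat.), CH2Cl2, 0 °C to rt
Reagents that add atoms: 3-methylbut-2-enoic acid, CC(C)=CC(=O)O
Why: Steglich esterification should acylate the unhindered equatorial C2 alcohol only, because the tertiary allylic C13 alcohol is too hindered to react at room temperature.

**Compound list**

1 | hex-5-enoic acid | C=CCCCC(=O)O | starting material
2 | 1-(hex-5-enoyl)imidazole | C=CCCCC(=O)n1ccnc1 | intermediate
3 | N-methoxy-N-methylhex-5-enamide | C=CCCCC(=O)N(C)OC | intermediate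
4 | (1-bromovinyl)trimethylsilane | C=C(Br)[Si](C)(C)C | starting material
5 | [1-(trimethylsilyl)vinyl]magnesium bromide | C=C([Mg]Br)[Si](C)(C)C | intermediate
6 | 2-(trimethylsilyl)octa-1,7-dien-3-one | C=CCCCC(=O)C(=C)[Si](C)(C)C | intermediate
7 | dimedone (5,5-dimethylcyclohexane-1,3-dione) | CC1(C)CC(=O)CC(=O)C1 | starting material
8 | 3-methoxy-5,5-dimethylcyclohex-2-en-1-one | COC1=CC(=O)CC(C)(C)C1 | intermediate
9 | lithium 5-methoxy-3,3-dimethylcyclohexa-1,5-dien-1-olate (kinetic enolate) | [Li+].[O-]C1=CC(C)(C)CC(OC)=C1 | intermediate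
10 | rac-3-methoxy-5,5-dimethyl-6-[3-oxo-2-(trimethylsilyl)oct-7-en-1-yl]cyclohex-2-en-1-one (mixture of epimers at the silyl-bearing carbon) | C=CCCCC(=O)C(CC1C(=O)C=C(OC)CC1(C)C)[Si](C)(C)C | intermediate
11 | rac-3-methoxy-5,5-dimethyl-6-(3-oxooct-7-en-1-yl)cyclohex-2-en-1-one | C=CCCCC(=O)CCC1C(=O)C=C(OC)CC1(C)C | intermediate
12 | rac-1-(but-3-en-1-yl)-7-methoxy-5,5-dimethyl-4,4a,5,6-tetrahydronaphthalen-2(3H)-one (C8 ketone, C9=C10, C1=C2 enol ether) | C=CCCC1=C2C=C(OC)CC(C)(C)C2CCC1=O | intermediate
13 | rac-1-(but-3-en-1-yl)-7-(2-hydroxyethoxy)-5,5-dimethyl-4,4a,5,6-tetrahydronaphthalen-2(3H)-one | C=CCCC1=C2C=C(OCCO)CC(C)(C)C2CCC1=O | intermediate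
14 | rac-1-(but-3-en-1-yl)-7,7-(ethylenedioxy)-5,5-dimethyl-4,4a,5,6,7,8-hexahydronaphthalen-2(3H)-one (C2 dioxolane, C8 ketone, C9=C10) | C=CCCC1=C2CC3(OCCO3)CC(C)(C)C2CCC1=O | intermediate
15 | (2R,4aR)-1-(but-3-en-1-yl)-7,7-(ethylenedioxy)-5,5-dimethyl-2,3,4,4a,5,6,7,8-octahydronaphthalen-2-ol (labdane 5R,8R; C8–OH anti to H5) | C=CCCC1=C2CC3(OCCO3)CC(C)(C)[C@H]2CC[C@H]1O | intermediate
16 | ethylzinc alkoxide of 15 | C=CCCC1=C2CC3(OCCO3)CC(C)(C)[C@H]2CC[C@H]1O[Zn]CC | intermediate
17 | (iodomethyl)zinc alkoxide of 15 | C=CCCC1=C2CC3(OCCO3)CC(C)(C)[C@H]2CC[C@H]1O[Zn]CI | intermediate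
18 | (8R)-2,2-(ethylenedioxy)-9,20-cyclo-15,16,17-trinor-ent-labd-13-en-8-ol (CH2 bridge C20 across C9–C10 on the hydroxyl face, anti to H5) | C=CCC[C@@]12C[C@]23CC4(OCCO4)CC(C)(C)[C@H]3CC[C@H]1O | intermediate
19 | 2,2-(ethylenedioxy)-9,20-cyclo-15,16,17-trinor-ent-labd-13-en-8-one | C=CCC[C@@]12C[C@]23CC4(OCCO4)CC(C)(C)[C@H]3CCC1=O | intermediate
20 | lithium C8(9)-enolate of 21 (C20 methyl on C10, trans to H5) | [Li+].C=CCCC1=C([O-])CC[C@@H]2C(C)(C)CC3(OCCO3)C[C@@]12C | intermediate
21 | 2,2-(ethylenedioxy)-15,16,17-trinor-ent-labd-13-en-8-one (trans-decalin; C9 chain equatorial, cis to C20) | C=CCC[C@@H]1C(=O)CC[C@@H]2C(C)(C)CC3(OCCO3)C[C@@]12C | intermediate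
22 | potassium C7(8)-enolate of 21 | [K+].C=CCC[C@@H]1C([O-])=CC[C@@H]2C(C)(C)CC3(OCCO3)C[C@@]12C | intermediate
23 | 2,2-(ethylenedioxy)-15,16,17-trinor-ent-labda-7,13-dien-8-yl trifluoromethanesulfonate | C=CCC[C@@H]1C(OS(=O)(=O)C(F)(F)F)=CC[C@@H]2C(C)(C)CC3(OCCO3)C[C@@]12C | intermediate
24 | 2,2-(ethylenedioxy)-15,16-dinor-ent-labda-7,13-diene | C=CCC[C@@H]1C(C)=CC[C@@H]2C(C)(C)CC3(OCCO3)C[C@@]12C | intermediate
25 | 2,2-(ethylenedioxy)-14,15-dinor-ent-labd-7-en-13-one | CC(=O)CC[C@@H]1C(C)=CC[C@@H]2C(C)(C)CC3(OCCO3)C[C@@]12C | intermediate
26 | ethyl (13E)-2,2-(ethylenedioxy)-ent-labda-7,13-dien-15-oate | CCOC(=O)/C=C(\C)CC[C@@H]1C(C)=CC[C@@H]2C(C)(C)CC3(OCCO3)C[C@@]12C | intermediate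
27 | (13E)-2,2-(ethylenedioxy)-ent-labda-7,13-dien-15-ol | OC/C=C(\C)CC[C@@H]1C(C)=CC[C@@H]2C(C)(C)CC3(OCCO3)C[C@@]12C | intermediate
28 | (13S,14S)-13,14-epoxy-2,2-(ethylenedioxy)-ent-labd-7-en-15-ol | OC[C@@H]4O[C@@]4(C)CC[C@@H]1C(C)=CC[C@@H]2C(C)(C)CC3(OCCO3)C[C@@]12C | intermediate
29 | 13,14-epoxy-2,2-(ethylenedioxy)-15-iodo-ent-labd-7-ene (epoxide configuration of 28) | IC[C@@H]4O[C@@]4(C)CC[C@@H]1C(C)=CC[C@@H]2C(C)(C)CC3(OCCO3)C[C@@]12C | intermediate
30 | (13S)-2,2-(ethylenedioxy)-ent-labda-7,14-dien-13-ol | C=C[C@@](C)(O)CC[C@@H]1C(C)=CC[C@@H]2C(C)(C)CC3(OCCO3)C[C@@]12C | intermediate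
31 | (13S)-13-hydroxy-ent-labda-7,14-dien-2-one | C=C[C@@](C)(O)CC[C@@H]1C(C)=CC[C@@H]2C(C)(C)CC(=O)C[C@@]12C | intermediate
32 | (2R,13S)-ent-labda-7,14-diene-2,13-diol (C2–OH equatorial) | C=C[C@@](C)(O)CC[C@@H]1C(C)=CC[C@@H]2C(C)(C)C[C@@H](O)C[C@@]12C | intermediate
33 | (2R,5R,9R,10R,13S)-13-hydroxylabda-7,14-dien-2-yl 3-methylbut-2-enoate | C=C[C@@](C)(O)CC[C@@H]1C(C)=CC[C@@H]2C(C)(C)C[C@@H](OC(=O)C=C(C)C)C[C@@]12C | target

**Step count and risks**

Total step count: 21. Longest linear sequence: 20 steps (from hex-5-enoic acid 1: steps 1, 2 and 4 to 21).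

Step 6 (acetal exchange at C2). The equilibrium may stall at the hydroxyethyl enol ether, traces of water may let the ketal migrate to C8, and the product may revert by vinylogous β-elimination on contact with base. The fallback sets out from 12 and returns at 14 under aprotic, kinetic control. 1,2-Bis(trimethylsilyloxy)ethane with catalytic Me3SiOTf in CH2Cl2 at −78 °C silylates the C8 oxygen, makes C2 an oxocarbenium carbon and closes the dioxolane there, giving the C8 trimethylsilyl dienol ether F1. Because C8 keeps its own oxygen throughout, the regiochemistry is fixed. Acetic acid-buffered Bu4NF in THF then releases the dienol, which tautomerises to the conjugated enone 14.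

Step 5 (aldol condensation onto the vinylogous ester). Addition of the C9 enolate to the deactivated C10 carbonyl may be too slow, so that retro-Michael cleavage or intermolecular condensation consumes 10. The fallback sets out from 10 and returns at 14, bypassing 12, by changing the order of events. Aqueous HCl in THF hydrolyses the enol ether and removes the silyl group to give the triketone F2, whose ring 1,3-dione offers a normal ketone carbonyl at C10 in its keto form. p-Toluenesulfonic acid in refluxing toluene with a water separator then effects the aldol condensation to the bicyclic ene-dione F3. Ketalisation of F3 with ethylene glycol and pyridinium p-toluenesulfonate under water removal gives 14, the less hindered C2 carbonyl being the one that is ketalised.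

Step 8 (directed cyclopropanation). Methylene transfer to the hindered tetrasubstituted C9=C10 alkene may be slow, so that excess zinc carbenoid cyclopropanates the terminal alkene or the Lewis-acidic zinc salts open the ketal. The fallback sets out from 15 and returns at 18 without a new compound. It uses a samarium carbenoid (Sm metal, catalytic HgCl2, ClCH2I, THF, −78 °C to rt), which transfers CH2 only to alkenes that carry an allylic hydroxyl, through an alkoxide-bound samarium species, and leaves isolated alkenes untouched. The same two bonds form on the same face, and chemoselectivity no longer depends on limiting the reagent.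

Further compounds
F1 | step 6 | rac-{[1-(but-3-en-1-yl)-7,7-(ethylenedioxy)-5,5-dimethyl-3,4,4a,5,6,7-hexahydronaphthalen-2-yl]oxy}trimethylsilane | C=CCCC1=C(O[Si](C)(C)C)CCC2C1=CC3(OCCO3)CC2(C)C
F2 | step 5 | rac-5,5-dimethyl-4-(3-oxooct-7-en-1-yl)cyclohexane-1,3-dione | C=CCCCC(=O)CCC1C(=O)CC(=O)CC1(C)C
F3 | step 5 | rac-1-(but-3-en-1-yl)-5,5-dimethyl-4,4a,5,6-tetrahydronaphthalene-2,7(3H,8H)-dione | C=CCCC1=C2CC(=O)CC(C)(C)C2CCC1=O
F0 | step 8 | none | none
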